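**Assumptions.** The SMILES is taken as authoritative: 5,8-dihydroxy-6-(3-hydroxy-3-methylbutyl)-3-(7-hydroxy-2,2-dimethyl-2H-chromen-6-yl)-4H-chromen-4-one, with H at C7. It has no stereocentres, so there is no enantiomer to control. Only compounds that contribute atoms are numbered; bases, catalysts, hydride and Lewis-acid reagents appear under conditions.

## Retrosynthetic overview

1. Target ⇐ desilylation ⇐ C6–side-chain bond made last by a new radical reductive alkylation of an isoflavone-5,8-quinone with an alkyl-catecholborane derived from 2-methylbut-3-en-2-ol. This step also delivers the 5,8-hydroquinone.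
2. Isoflavone-5,8-quinone ⇐ Fremy's salt (Teuber) oxidation of an 8-hydroxyisoflavone.
3. 8-Hydroxyisoflavone ⇐ Suzuki coupling of 8-hydroxy-3-iodochromone with a 7-silyloxy-2,2-dimethylchromen-6-yl boronate.
4. Iodochromone ⇐ 2'-hydroxy-3'-methoxyacetophenone (enaminone, then iodocyclisation). Chromene ⇐ 4-bromoresorcinol + 3-methylbut-2-enoic acid (chromanone, then chromene).
5. Ring order: pyranone ring on the A ring and dimethylpyran ring on the B ring are built separately, the two halves are joined, then the A ring is oxidised to the quinone and alkylated.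

## Route

**Step 1**
Reactants: 1, 1-(2-hydroxy-3-methoxyphenyl)ethan-1-one; 2, N,N-dimethylformamide dimethyl acetal
Product: 3, (E)-3-(dimethylamino)-1-(2-hydroxy-3-methoxyphenyl)prop-2-en-1-one
Conditions: DMF-DMA (2 equiv), PhMe, 100 °C
Reagents that add atoms: 2, DMF-DMA, COC(OC)N(C)C
Why: Aminomethylenation of the methyl ketone gives the thermodynamic E-enaminone; the chelated phenol is not touched.

**Step 2**
Reactants: 3; 4, iodine
Product: 5, 3-iodo-8-methoxy-4H-chromen-4-one
Conditions: I2 (1.5 equiv), CHCl3, rt; aq. Na2S2O3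
Reagents that add atoms: 4, iodine, II
Why: Gammill iodocyclisation: α-iodination of the enaminone, then phenol addition–elimination with loss of Me2NH closes the pyranone.

**Step 3**
Reactants: 5
Product: 6, 8-hydroxy-3-iodo-4H-chromen-4-one
Conditions: BBr3 (3 equiv), CH2Cl2, −78 °C → rt
Reagents that add atoms: none
Why: BBr3 aryl methyl ether cleavage, done here because no acid-sensitive group is present yet.

**Step 4**
Reactants: 7, 4-bromobenzene-1,3-diol; 8, 3-methylbut-2-enoic acid
Product: 9, 6-bromo-7-hydroxy-2,2-dimethylchroman-4-one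
Conditions: MeSO3H/P2O5 (Eaton's reagent), 70 °C
Reagents that add atoms: 8, 3-methylbut-2-enoic acid, CC(C)=CC(=O)O
Why: Friedel–Crafts acylation at the only unhindered activated carbon (para to one OH, ortho to the other), then oxa-Michael closure; the bromine pre-sets the linear coupling site.

**Step 5**
Reactants: 9; 10, chlorotriisopropylsilane
Product: 11, 6-bromo-2,2-dimethyl-7-(triisopropylsilyloxy)chroman-4-one
Conditions: TIPSCl, imidazole, DMF, rt
Reagents that add atoms: 10, TIPSCl, CC(C)[Si](Cl)(C(C)C)C(C)C
Why: Phenol silylation; TIPS survives aryllithium at −78 °C, aqueous base, Fremy's salt and the radical step, and leaves with fluoride.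

**Step 6**
Reactants: 11
Product: 12, 6-bromo-2,2-dimethyl-7-(triisopropylsilyloxy)chroman-4-ol (racemic)
Conditions: NaBH4, THF/MeOH, 0 °C
Reagents that add atoms: none
Why: Borohydride reduction of the aryl ketone; the racemic carbinol centre is removed in the next step.

**Step 7**
Reactants: 12
Product: 13, 6-bromo-2,2-dimethyl-7-(triisopropylsilyloxy)-2H-chromene
Conditions: p-TsOH·H2O (5 mol%), PhMe, 80 °C
Reagents that add atoms: none
Why: Acid-catalysed E1 dehydration of the benzylic alcohol (cation stabilised by the para silyloxy oxygen) gives the conjugated chromene.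

**Step 8**
Reactants: 13; 14, 2-isopropoxy-4,4,5,5-tetramethyl-1,3,2-dioxaborolane
Product: 15, 2-[2,2-dimethyl-7-(triisopropylsilyloxy)-2H-chromen-6-yl]-4,4,5,5-tetramethyl-1,3,2-dioxaborolane
Conditions: n-BuLi, THF, −78 °C; then iPrOBpin, −78 °C → rt
Reagents that add atoms: 14, iPrOBpin, CC(C)OB1OC(C)(C)C(C)(C)O1
Why: Bromine–lithium exchange and borate trapping; holding −78 °C suppresses retro-Brook migration of the bulky TIPS group.

**Step 9**
Reactants: 6; 15
Product: 16, 3-[2,2-dimethyl-7-(triisopropylsilyloxy)-2H-chromen-6-yl]-8-hydroxy-4H-chromen-4-one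
Conditions: Pd(OAc)2 (5 mol%), SPhos (10 mol%), K3PO4, PhMe/H2O, 70 °C, degassed
Reagents that add atoms: none (both partners are listed reactants)
Why: Suzuki–Miyaura coupling of the 3-iodochromone with the hindered aryl boronate; the 8-phenoxide formed in situ lowers pyranone electrophilicity so the ring tolerates the base.

**Step 10**
Reactants: 16; 17, potassium nitrosodisulfonate (Fremy's salt)
Product: 18, 3-[2,2-dimethyl-7-(triisopropylsilyloxy)-2H-chromen-6-yl]-4H-chromene-4,5,8-trione
Conditions: (KSO3)2NO (2.5 equiv), KH2PO4 buffer, acetone/H2O, rt; use at once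
Reagents that add atoms: 17, Fremy's salt, [K+].[K+].[O]N(S(=O)(=O)[O-])S(=O)(=O)[O-] (supplies the C5 oxygen)
Why: Teuber oxidation: the only free phenol gives a phenoxyl radical that is oxygenated at the unsubstituted para carbon C5 to the p-quinone; the chromene alkene and silyl ether are inert to this reagent.

**Step 11**
Reactants: 19, 2-methylbut-3-en-2-ol; 20, chlorotrimethylsilane
Product: 21, trimethyl[(2-methylbut-3-en-2-yl)oxy]silane
Conditions: TMSCl, imidazole, CH2Cl2, 0 °C → rt; distil
Reagents that add atoms: 20, TMSCl, C[Si](C)(C)Cl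
Why: Silylation masks the tertiary OH so it cannot bind boron in the next two steps.

**Step 12**
Reactants: 21; 22, catecholborane
Product: 23, 2-[3-methyl-3-(trimethylsilyloxy)butyl]-1,3,2-benzodioxaborole (used as solution)
Conditions: catecholborane (1.0 equiv), 21 (1.2 equiv), MeCONMe2 (10 mol%), CH2Cl2, 40 °C
Reagents that add atoms: 22, catecholborane, B1Oc2ccccc2O1
Why: Amide-catalysed anti-Markovnikov hydroboration of the terminal alkene; excess alkene leaves no B–H to reduce the quinone later.

**Step 13**
Reactants: 18; 23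
Product: 24, 3-[2,2-dimethyl-7-(triisopropylsilyloxy)-2H-chromen-6-yl]-5,8-dihydroxy-6-[3-methyl-3-(trimethylsilyloxy)butyl]-4H-chromen-4-one (used crude)
Conditions: 23 (1.5 equiv), CH2Cl2/THF, 0 °C → rt, slow addition of 18, trace air as initiator; then MeOH, pH 7 buffer, aq. Na2S2O4 wash
Reagents that add atoms: 23 (transfers the 3-methyl-3-(trimethylsilyloxy)butyl group), CC(C)(O[Si](C)(C)C)CCB1Oc2ccccc2O1; work-up water supplies only H
Why: Proposed new method: regioselective radical-chain reductive C6-alkylation of a chromone-fused 5,8-quinone by a B-alkylcatecholborane — trace O2 releases the primary alkyl radical from 23, which adds to C6 because C6 is β to C8=O, the more electrophilic carbonyl (C5=O is deactivated as a vinylogous ester through O1–C8a=C4a–C5=O), the resulting O8-centred semiquinone radical (stabilised by the adjacent O1) attacks boron of 23 to give the aryl borate and the next alkyl radical, and tautomerisation aromatises to the chelated 5-OH hydroquinone, so one step forms the C6–C bond and sets the hydroquinone oxidation level without any A-ring protecting group; the quinone is added slowly to keep its concentration low and limit redox exchange with product, and THF limits boron chelation at the C4/C5 carbonyls that would steer to C7; closest known reaction type is the radical-chain 1,4-reductive alkylation of simple p-benzoquinones and naphthoquinones with trialkylboranes or B-alkylcatecholboranes, not shown on chromone- or other pyranone-fused quinones.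

**Step 14**
Reactants: 24
Product: 25, 5,8-dihydroxy-6-(3-hydroxy-3-methylbutyl)-3-(7-hydroxy-2,2-dimethyl-2H-chromen-6-yl)-4H-chromen-4-one
Conditions: TBAF (2.5 equiv), AcOH (3 equiv), THF, 0 °C → rt, Ar
Reagents that add atoms: none
Why: Buffered fluoride desilylation removes the aryl TIPS and tertiary TMS ethers together; no acid is used, so the tertiary alcohol cannot cyclise onto the 5-OH and the chromene is untouched.

## Compound list

1 | 1-(2-hydroxy-3-methoxyphenyl)ethan-1-one | CC(=O)c1cccc(OC)c1O | starting material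
2 | N,N-dimethylformamide dimethyl acetal | COC(OC)N(C)C | starting material
3 | (E)-3-(dimethylamino)-1-(2-hydroxy-3-methoxyphenyl)prop-2-en-1-one | CN(C)/C=C/C(=O)c1cccc(OC)c1O | intermediate
4 | iodine | II | starting material
5 | 3-iodo-8-methoxy-4H-chromen-4-one | COc1cccc2c(=O)c(I)coc12 | intermediate
6 | 8-hydroxy-3-iodo-4H-chromen-4-one | Oc1cccc2c(=O)c(I)coc12 | intermediate
7 | 4-bromobenzene-1,3-diol | Oc1ccc(Br)c(O)c1 | starting material
8 | 3-methylbut-2-enoic acid | CC(C)=CC(=O)O | starting material
9 | 6-bromo-7-hydroxy-2,2-dimethylchroman-4-one | CC1(C)CC(=O)c2cc(Br)c(O)cc2O1 | intermediate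
10 | chlorotriisopropylsilane | CC(C)[Si](Cl)(C(C)C)C(C)C | starting material
11 | 6-bromo-2,2-dimethyl-7-(triisopropylsilyloxy)chroman-4-one | CC1(C)CC(=O)c2cc(Br)c(O[Si](C(C)C)(C(C)C)C(C)C)cc2O1 | intermediate
12 | 6-bromo-2,2-dimethyl-7-(triisopropylsilyloxy)chroman-4-ol (racemic) | CC1(C)CC(O)c2cc(Br)c(O[Si](C(C)C)(C(C)C)C(C)C)cc2O1 | intermediate
13 | 6-bromo-2,2-dimethyl-7-(triisopropylsilyloxy)-2H-chromene | CC1(C)C=Cc2cc(Br)c(O[Si](C(C)C)(C(C)C)C(C)C)cc2O1 | intermediate
14 | 2-isopropoxy-4,4,5,5-tetramethyl-1,3,2-dioxaborolane | CC(C)OB1OC(C)(C)C(C)(C)O1 | starting material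
15 | 2-[2,2-dimethyl-7-(triisopropylsilyloxy)-2H-chromen-6-yl]-4,4,5,5-tetramethyl-1,3,2-dioxaborolane | CC1(C)C=Cc2cc(B3OC(C)(C)C(C)(C)O3)c(O[Si](C(C)C)(C(C)C)C(C)C)cc2O1 | intermediate
16 | 3-[2,2-dimethyl-7-(triisopropylsilyloxy)-2H-chromen-6-yl]-8-hydroxy-4H-chromen-4-one | Oc1cccc2c(=O)c(-c3cc4c(cc3O[Si](C(C)C)(C(C)C)C(C)C)OC(C)(C)C=C4)coc12 | intermediate
17 | potassium nitrosodisulfonate (Fremy's salt) | [K+].[K+].[O]N(S(=O)(=O)[O-])S(=O)(=O)[O-] | starting material
18 | 3-[2,2-dimethyl-7-(triisopropylsilyloxy)-2H-chromen-6-yl]-4H-chromene-4,5,8-trione | O=C1C=CC(=O)C2=C1OC=C(C2=O)c1cc2c(cc1O[Si](C(C)C)(C(C)C)C(C)C)OC(C)(C)C=C2 | intermediate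
19 | 2-methylbut-3-en-2-ol | CC(C)(O)C=C | starting material
20 | chlorotrimethylsilane | C[Si](C)(C)Cl | starting material
21 | trimethyl[(2-methylbut-3-en-2-yl)oxy]silane | CC(C)(O[Si](C)(C)C)C=C | intermediate
22 | catecholborane | B1Oc2ccccc2O1 | starting material
23 | 2-[3-methyl-3-(trimethylsilyloxy)butyl]-1,3,2-benzodioxaborole | CC(C)(O[Si](C)(C)C)CCB1Oc2ccccc2O1 | intermediate
24 | 3-[2,2-dimethyl-7-(triisopropylsilyloxy)-2H-chromen-6-yl]-5,8-dihydroxy-6-[3-methyl-3-(trimethylsilyloxy)butyl]-4H-chromen-4-one | CC(C)(O[Si](C)(C)C)CCc1cc(O)c2occ(-c3cc4c(cc3O[Si](C(C)C)(C(C)C)C(C)C)OC(C)(C)C=C4)c(=O)c2c1O | intermediate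
25 | 5,8-dihydroxy-6-(3-hydroxy-3-methylbutyl)-3-(7-hydroxy-2,2-dimethyl-2H-chromen-6-yl)-4H-chromen-4-one | CC(C)(O)CCc1cc(O)c2occ(-c3cc4c(cc3O)OC(C)(C)C=C4)c(=O)c2c1O | target

## Summary

Total steps: 14.
Longest linear sequence: 9 (steps 4, 5, 6, 7, 8, 9, 10, 13, 14).

Three steps most likely to fail:

1. **Step 13 (proposed new reductive quinone alkylation).** Risks are the C7 regioisomer, redox exchange between product and unreacted quinone, and O-alkylation. Fallback with known chemistry: install the side chain before the chromone is built. From 1-(2-hydroxy-3,6-dimethoxyphenyl)ethanone, brominate with NBS para to the OH, run a Sonogashira coupling with 2-methylbut-3-yn-2-ol and hydrogenate. Then DMF-DMA/I2, CAN oxidative demethylation to the 6-alkyl-3-iodochromone-5,8-dione, Na2S2O4 reduction and bis-silylation, Suzuki coupling with 15, and fluoride deprotection.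

2. **Step 10 (Teuber oxidation).** The 8-hydroxychromone is an electron-poor phenol and may oxidise slowly, and the quinone may hydrolyse at C2. Fallback: change the A-ring precursor to 5-hydroxy-3-iodo-8-methoxychromone, made from 1,2,4-trimethoxybenzene by ortho-lithiation/acetylation, BCl3, DMF-DMA/I2 and a second BCl3 demethylation. After the Suzuki coupling, generate the same quinone by PhI(OAc)2 oxidative demethylation of the p-methoxyphenol.

3. **Step 9 (Suzuki coupling).** The ortho-TIPSO boronate is hindered and may protodeboronate, and the pyranone may open under base. Fallback: base-free Negishi coupling of the arylzinc made from 13 (n-BuLi, then ZnCl2) with the 8-O-silyl derivative of 6; the 8-silyl group is removed selectively before step 10.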